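**Strategy**

Everything rests on the bond between the bridging CH2 and C7 of the aromatic isochroman ring. That carbon is the only free position of a resorcinol ring, flanked by the C6 and C8 hydroxyls, and is a strong carbon nucleophile; the CH2 sits on C7 of the quinone-methide ring, the central carbon of an enolised 1,3-dione (C6–OH, C8=O). In one operation the key step unmasks a 7-methylidene-6,8-dione from the Mannich salt of decarboxycitrinin and traps it with decarboxydihydrocitrinin by conjugate Friedel–Crafts addition, which gives the target without protecting groups. Both partners derive from one monomer, built from an aryl Grignard reagent and (2S,3S)-2,3-epoxybutane.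

Key step: step 9

Assumption: the 6-hydroxy-8-oxo form drawn for the quinone-methide ring and its 8-hydroxy-6-oxo tautomer interconvert freely, so no step addresses the tautomer; compounds 1 and 6 are taken as purchased.

**Route**

Step 1
Reactants: 1 1,3-bis(benzyloxy)-5-bromobenzene
Product: 3 2,4-bis(benzyloxy)-6-bromobenzaldehyde, via aryl iminium salt 2 (not isolated)
Conditions: POCl3, DMF, 0 → 90 °C; then H2O, rt
Reagents that add atoms: N,N-dimethylformamide CN(C)C=O; water O
Why: Vilsmeier–Haack formylation, in which the chloroiminium ion should attack the ring carbon next to bromine (para to one benzyloxy group, ortho to the other) in preference to the more crowded carbon between the two benzyloxy groups, and water hydrolyses iminium salt 2.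

Step 2
Reactants: 3 2,4-bis(benzyloxy)-6-bromobenzaldehyde
Product: 5 1,5-bis(benzyloxy)-3-bromo-2-methylbenzene, via benzylic alcohol 4 (not isolated)
Conditions: Et3SiH (3 equiv), TFA, CH2Cl2, 0 °C → rt
Reagents that add atoms: none
Why: Ionic hydrogenation, in which the protonated aldehyde and then the 2,4-dialkoxy-stabilised benzylic cation from alcohol 4 each accept hydride from the silane, while the aryl bromide and the benzyl ethers should stay intact.

Step 3
Reactants: 5 1,5-bis(benzyloxy)-3-bromo-2-methylbenzene; 6 (2S,3S)-2,3-epoxybutane
Product: 8 (2S,3S)-3-[3,5-bis(benzyloxy)-2-methylphenyl]butan-2-ol, via aryl Grignard reagent 7 (not isolated)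
Conditions: Mg, THF, reflux; then CuI (10 mol%), 6, −30 °C → rt; aq. NH4Cl
Reagents that add atoms: none
Why: Copper-catalysed SN2 opening of the C2-symmetric trans-epoxide by the aryl Grignard reagent, in which inversion at either of the two equivalent carbons sets the benzylic centre as S (C4 of the target) and leaves the carbinol centre S (erythro alcohol).

Step 4
Reactants: 8 (2S,3S)-3-[3,5-bis(benzyloxy)-2-methylphenyl]butan-2-ol
Product: 10 (2R,3S)-3-[3,5-bis(benzyloxy)-2-methylphenyl]butan-2-ol, via inverted 4-nitrobenzoate 9 (not isolated)
Conditions: 4-O2NC6H4CO2H, PPh3, DIAD, THF, 0 °C → rt; then K2CO3 (0.2 equiv), MeOH, rt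
Reagents that add atoms: 4-nitrobenzoic acid O=C(O)c1ccc(cc1)[N+](=O)[O-]
Why: Mitsunobu inversion, in which the carboxylate displaces the oxyphosphonium group by SN2 and turns the carbinol centre from S to R (C3 of the target), the meta-alkoxy groups disfavouring aryl participation, and methanolysis of the activated ester 9 in the same flask frees the threo alcohol.

Step 5
Reactants: 10 (2R,3S)-3-[3,5-bis(benzyloxy)-2-methylphenyl]butan-2-ol
Product: 12 (3R,4S)-6,8-bis(benzyloxy)-3,4,5-trimethylisochroman, via methoxymethyl ether 11 (not isolated)
Conditions: CH2(OMe)2 (3 equiv), TMSOTf (0.2 equiv), CH2Cl2, 0 °C → rt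
Reagents that add atoms: dimethoxymethane COCOC
Why: Oxa-Pictet–Spengler cyclisation, in which mixed acetal 11 ionises to an oxocarbenium ion that closes (6-endo) onto the ring carbon ortho to the side chain, activated by one para and one ortho benzyloxy group, without touching either stereocentre.

Step 6
Reactants: 12 (3R,4S)-6,8-bis(benzyloxy)-3,4,5-trimethylisochroman
Product: 13 (3R,4S)-3,4,5-trimethylisochroman-6,8-diol (decarboxydihydrocitrinin)
Conditions: H2 (1 atm), 10% Pd/C, EtOAc, rt
Reagents that add atoms: none
Why: Hydrogenolysis of the two aryl benzyl ethers over palladium should be much faster than cleavage of the cyclic benzylic dialkyl ether, so the isochroman ring is kept.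

Step 7
Reactants: 13 (3R,4S)-3,4,5-trimethylisochroman-6,8-diol
Product: 14 (3R,4S)-6-hydroxy-3,4,5-trimethyl-3,4-dihydroisochromen-8-one (decarboxycitrinin)
Conditions: 13 added slowly to DDQ (1.0 equiv), THF, −20 → 0 °C
Reagents that add atoms: none
Why: DDQ dehydrogenation by hydride abstraction from C1, which is benzylic, alpha to the ring oxygen and ortho/para to the two hydroxyls, followed by loss of a phenolic proton to give the quinone methide, with inverse addition keeping free 13 away from the electrophilic C1 of the product.

Step 8
Reactants: 14 (3R,4S)-6-hydroxy-3,4,5-trimethyl-3,4-dihydroisochromen-8-one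
Product: 15 (3R,4S)-7-[(dimethylamino)methyl]-6-hydroxy-3,4,5-trimethyl-3,4-dihydroisochromen-8-one hydroiodide
Conditions: CH2=NMe2+ I− (1.0 equiv), MeCN, 0 °C → rt; Et2O, filtration
Reagents that add atoms: N,N-dimethylmethyleneiminium iodide (Eschenmoser's salt) C=[N+](C)C.[I-]
Why: Mannich reaction at C7, the central carbon of the enolised 1,3-dione and the only nucleophilic carbon of 14, with the product collected as its ammonium salt, in which the enol is not deprotonated and elimination is held back.

Step 9
Reactants: 15 (3R,4S)-7-[(dimethylamino)methyl]-6-hydroxy-3,4,5-trimethyl-3,4-dihydroisochromen-8-one hydroiodide; 13 (3R,4S)-3,4,5-trimethylisochroman-6,8-diol (1.3 equiv)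
Product: 17 dicitrinone I, via 7-methylidene-6,8-dione 16 (not isolated)
Conditions: NaOAc (2 equiv), MeCN, rt → 50 °C
Reagents that add atoms: none
Why: Acetate frees the zwitterion of 15, which loses dimethylamine by E1cB to give the 7-methylidene-6,8-dione 16, a doubly activated and unhindered acceptor of the ortho-quinone-methide type; C7 of 13 adds to its exocyclic CH2, and rearomatisation of the diol ring with enolisation of the dione ring gives 17. The closest known reaction type is the elimination/Michael (ortho-quinone-methide Friedel–Crafts) alkylation of phenols by Mannich bases of cyclic 1,3-diones, 4-hydroxycoumarins and 2-hydroxyquinones. No ring is closed and no stereocentre is formed; C3 and C4 of both halves are untouched, and the acetate buffer keeps the quinone-methide ring as its enol or enolate, which protects C4 from epimerisation. The step needs cross-coupling over homo-coupling, C- over O-alkylation, and attack at the exocyclic CH2 and not at C1 of a quinone methide. The first is secured because the CH2 is already fixed on the electrophile, whose own C7 is blocked, while 13 has a single free ring carbon; the second because O-adducts revert while the C-adduct rearomatises irreversibly. The third is secured because C1 is only a vinylogous ester carbon and is not activated in the absence of acid.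

**Compound list**

1 | 1,3-bis(benzyloxy)-5-bromobenzene | Brc1cc(OCc2ccccc2)cc(OCc2ccccc2)c1 | starting material
2 | [2,4-bis(benzyloxy)-6-bromophenyl]methylidene(dimethyl)iminium dichlorophosphate | C[N+](C)=Cc1c(Br)cc(OCc2ccccc2)cc1OCc1ccccc1.[O-]P(=O)(Cl)Cl | intermediate (not isolated)
3 | 2,4-bis(benzyloxy)-6-bromobenzaldehyde | O=Cc1c(Br)cc(OCc2ccccc2)cc1OCc1ccccc1 | intermediate
4 | [2,4-bis(benzyloxy)-6-bromophenyl]methanol | OCc1c(Br)cc(OCc2ccccc2)cc1OCc1ccccc1 | intermediate (not isolated)
5 | 1,5-bis(benzyloxy)-3-bromo-2-methylbenzene | Cc1c(Br)cc(OCc2ccccc2)cc1OCc1ccccc1 | intermediate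
6 | (2S,3S)-2,3-epoxybutane (trans-2,3-dimethyloxirane) | C[C@@H]1O[C@H]1C | starting material
7 | [3,5-bis(benzyloxy)-2-methylphenyl]magnesium bromide | Cc1c([Mg]Br)cc(OCc2ccccc2)cc1OCc1ccccc1 | intermediate (not isolated)
8 | (2S,3S)-3-[3,5-bis(benzyloxy)-2-methylphenyl]butan-2-ol | O[C@@H](C)[C@H](c1cc(OCc2ccccc2)cc(OCc2ccccc2)c1C)C | intermediate
9 | (2R,3S)-3-[3,5-bis(benzyloxy)-2-methylphenyl]butan-2-yl 4-nitrobenzoate | O=C(O[C@H](C)[C@H](c1cc(OCc2ccccc2)cc(OCc2ccccc2)c1C)C)c1ccc(cc1)[N+](=O)[O-] | intermediate (not isolated)
10 | (2R,3S)-3-[3,5-bis(benzyloxy)-2-methylphenyl]butan-2-ol | O[C@H](C)[C@H](c1cc(OCc2ccccc2)cc(OCc2ccccc2)c1C)C | intermediate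
11 | 1,5-bis(benzyloxy)-3-[(2S,3R)-3-(methoxymethoxy)butan-2-yl]-2-methylbenzene | COCO[C@H](C)[C@H](c1cc(OCc2ccccc2)cc(OCc2ccccc2)c1C)C | intermediate (not isolated)
12 | (3R,4S)-6,8-bis(benzyloxy)-3,4,5-trimethylisochroman | c1c(OCc3ccccc3)c(C)c2c(c1OCc4ccccc4)CO[C@H](C)[C@H]2C | intermediate
13 | (3R,4S)-3,4,5-trimethylisochroman-6,8-diol (decarboxydihydrocitrinin) | c1c(O)c(C)c2c(c1O)CO[C@H](C)[C@H]2C | intermediate
14 | (3R,4S)-6-hydroxy-3,4,5-trimethyl-3,4-dihydroisochromen-8-one (decarboxycitrinin) | CC1=C2C(=CO[C@H](C)[C@H]2C)C(=O)C=C1O | intermediate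
15 | (3R,4S)-7-[(dimethylamino)methyl]-6-hydroxy-3,4,5-trimethyl-3,4-dihydroisochromen-8-one hydroiodide | CC1=C2C(=CO[C@H](C)[C@H]2C)C(=O)C(C[NH+](C)C)=C1O.[I-] | intermediate
16 | (3R,4S)-3,4,5-trimethyl-7-methylidene-3,4-dihydroisochromene-6,8-dione | CC1=C2C(=CO[C@H](C)[C@H]2C)C(=O)C(=C)C1=O | intermediate (not isolated)
17 | dicitrinone I, (3R,4S)-7-{[(3R,4S)-6,8-dihydroxy-3,4,5-trimethyl-3,4-dihydro-1H-isochromen-7-yl]methyl}-6-hydroxy-3,4,5-trimethyl-3,4-dihydroisochromen-8-one | CC1=C2C(=CO[C@H](C)[C@H]2C)C(=O)C(Cc2c(O)c(C)c3c(c2O)CO[C@H](C)[C@H]3C)=C1O | target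

**Count and risks**

Total step count: 9.
Longest linear sequence: 9 steps (1 → 17); diol 13 enters a second time in step 9 as the nucleophile.

Steps most likely to fail:

1. Step 9. The methylidene dione may be captured by a second dione unit or oligomerise before the diol adds, and the diol may add to C1 of a quinone methide instead of the exocyclic CH2. The fallback moves the union to the phenol oxidation level, where the electrophile is an ordinary ortho-quinone methide and no C1 acceptor is present. It sets out from 13: Eschenmoser's salt in MeCN should give (3R,4S)-7-[(dimethylamino)methyl]-3,4,5-trimethylisochroman-6,8-diol hydroiodide F1. Heating F1 with a second equivalent of 13 (NaOAc, dioxane, 90 °C) forms the same CH2–aryl bond and should give the symmetric bis[(3R,4S)-6,8-dihydroxy-3,4,5-trimethylisochroman-7-yl]methane F2. Dehydrogenation of one ring of F2 with one equivalent of DDQ at low temperature, where either ring leads to the same product, comes back to the route at 17.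

2. Step 7. Hydride abstraction may not stop after one C–H bond on the electron-rich free diol, and unreacted diol may add to C1 of the quinone methide as it forms. The fallback oxidises while the phenols are still masked. It sets out from 12: DDQ in CH2Cl2/MeOH should give the C1 acetal (3R,4S)-6,8-bis(benzyloxy)-1-methoxy-3,4,5-trimethylisochroman F3 as a mixture of C1 epimers. Debenzylation with BCl3 and pentamethylbenzene in CH2Cl2 at −78 °C, followed by aqueous NaHCO3, removes both benzyl groups and the acetal methanol, and comes back to the route at 14 without any hydrogenation that could reduce the quinone methide.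

3. Step 4. The oxyphosphonium intermediate may undergo E2 elimination towards the conjugated styrene, and aryl participation may erode the inversion. The fallback replaces substitution by an oxidation–reduction sequence. It sets out from 8: Dess–Martin periodinane (NaHCO3, CH2Cl2) should give (S)-3-[3,5-bis(benzyloxy)-2-methylphenyl]butan-2-one F4 without enolisation. Felkin–Anh-controlled reduction with L-Selectride in THF at −78 °C, with hydride entering anti to the aryl group, should give the threo alcohol and comes back to the route at 10.

**Further compounds**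

F1 | step 9 | (3R,4S)-7-[(dimethylamino)methyl]-3,4,5-trimethylisochroman-6,8-diol hydroiodide | C[NH+](C)Cc1c(O)c(C)c2c(c1O)CO[C@H](C)[C@H]2C.[I-]
F2 | step 9 | bis[(3R,4S)-6,8-dihydroxy-3,4,5-trimethylisochroman-7-yl]methane | C(c1c(O)c(C)c2c(c1O)CO[C@H](C)[C@H]2C)c1c(O)c(C)c2c(c1O)CO[C@H](C)[C@H]2C
F3 | step 7 | (3R,4S)-6,8-bis(benzyloxy)-1-methoxy-3,4,5-trimethylisochroman (C1 epimers) | c1c(OCc3ccccc3)c(C)c2c(c1OCc4ccccc4)C(OC)O[C@H](C)[C@H]2C
F4 | step 4 | (S)-3-[3,5-bis(benzyloxy)-2-methylphenyl]butan-2-one | CC(=O)[C@H](c1cc(OCc2ccccc2)cc(OCc2ccccc2)c1C)C
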